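**Strategy**

Everything rests on disconnecting C2–C3 of ring C. In the forward sense a rhodium carbenoid at C3, generated from a diazoketone attached to C4a of ring A, inserts into a C2–H bond of the benzylic ether on O8a; one operation thus makes C2–C3, closes the six-membered ring C and sets C2. The feature used is the C2 methylene itself: bonded to O1 and to the donor-substituted ring B, its C–H bonds are the best hydride donors that C3 can reach. The precursor is a ring A diazoketone, silylated at O5 and O7, that already carries the (R)-side chain at C8 and the silylated ring B benzyl group on O8a.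

Key step: step 14

**Remarks**

- Abbreviations: TBS = tert-butyldimethylsilyl, TIPS = triisopropylsilyl, TES = triethylsilyl. Flavanone numbering (O1, C2, C3, C4, C4a, C5–C8, C8a; side chain C1''–C6'') is used for ring positions from step 13 on.
- Catalyst: Rh2(PTTL)4, i.e. Rh2[N-phthaloyl-tert-leucinate]4, is used as the enantiomer that delivers 2S; the sense of induction is to be established on the first run.
- Design choices: O5 and O7 both carry TIPS, put on in one operation. The (R)-side chain is built by auxiliary-controlled alkylation, which needs no carbon excision. Compounds 1, 2, 5, 12 and 15 are taken as commercial.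

**Route**

Step 1
Reactants: 1 (S)-4-benzyloxazolidin-2-one; 2 3-methylbut-2-enoyl chloride
Product: 4 (S)-4-benzyl-3-(3-methylbut-2-enoyl)oxazolidin-2-one, via lithium oxazolidinide 3 (not isolated)
Conditions: n-BuLi (1.0 equiv), THF, −78 °C; then 2, −78 → 0 °C
Reagents that add atoms: none
Why: N-acylation of the lithiated oxazolidinone with an acid chloride is the standard entry to N-acyl oxazolidinones, and the absence of an amine base keeps the enoyl double bond in conjugation.

Step 2
Reactants: 4 (S)-4-benzyl-3-(3-methylbut-2-enoyl)oxazolidin-2-one; 5 prenyl bromide (1-bromo-3-methylbut-2-ene)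
Product: 7 (S)-4-benzyl-3-[(2S)-5-methyl-2-(prop-1-en-2-yl)hex-4-enoyl]oxazolidin-2-one, via sodium dienolate 6 (not isolated)
Conditions: NaN(SiMe3)2 (1.05 equiv), THF, −78 °C; then 5 (3 equiv), −78 → −30 °C
Reagents that add atoms: none
Why: Deconjugative Evans-type α-alkylation, in which γ-deprotonation gives the chelated (Z)-dienolate that reacts at the α-carbon with the allylic bromide on the face opposite the 4-benzyl group, so that the (S)-auxiliary sets the (2S) centre (the future C2'') and the isopropenyl group is created at the same time.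

Step 3
Reactants: 7 (S)-4-benzyl-3-[(2S)-5-methyl-2-(prop-1-en-2-yl)hex-4-enoyl]oxazolidin-2-one
Product: 8 (S)-4-benzyl-3-[(2S)-3-(3,3-dimethyloxiran-2-yl)-2-(prop-1-en-2-yl)propanoyl]oxazolidin-2-one (both epimers at the oxirane CH)
Conditions: mCPBA (1.05 equiv), NaHCO3, CH2Cl2, 0 °C
Reagents that add atoms: mCPBA, O=C(OO)c1cccc(Cl)c1
Why: Prilezhaev epoxidation should select the trisubstituted, more electron-rich prenyl double bond over the 1,1-disubstituted isopropenyl group, which is also deactivated by the neighbouring imide, and the unselectively formed oxirane centre is erased in step 4.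

Step 4
Reactants: 8 (S)-4-benzyl-3-[(2S)-3-(3,3-dimethyloxiran-2-yl)-2-(prop-1-en-2-yl)propanoyl]oxazolidin-2-one
Product: 9 (2S)-5-methyl-2-(prop-1-en-2-yl)hexane-1,5-diol
Conditions: LiAlH4 (3 equiv), THF, 0 °C → rt; then H2O, aq. NaOH
Reagents that add atoms: none
Why: Hydride reduction cleaves the imide to the primary alcohol with release of the auxiliary and opens the trisubstituted epoxide at its less substituted carbon, so that steps 3 and 4 together amount to Markovnikov hydration of the prenyl double bond without touching the stereocentre.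

Step 5
Reactants: 9 (2S)-5-methyl-2-(prop-1-en-2-yl)hexane-1,5-diol
Product: 10 (5S)-6-iodo-2-methyl-5-(prop-1-en-2-yl)hexan-2-ol
Conditions: I2, PPh3, imidazole, CH2Cl2, 0 °C
Reagents that add atoms: iodine, II
Why: Garegg–Samuelsson (Appel-type) iodination converts only the primary alcohol, because the tertiary alkoxyphosphonium ion cannot be displaced by iodide, and the substitution takes place at CH2 and not at the stereocentre.

Step 6
Reactants: 10 (5S)-6-iodo-2-methyl-5-(prop-1-en-2-yl)hexan-2-ol
Product: 11 triethyl{[(5S)-6-iodo-2-methyl-5-(prop-1-en-2-yl)hexan-2-yl]oxy}silane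
Conditions: TESOTf, 2,6-lutidine, CH2Cl2, −78 → 0 °C
Reagents that add atoms: triethylsilyl triflate, CC[Si](CC)(CC)OS(=O)(=O)C(F)(F)F
Why: Silylation of a hindered tertiary alcohol needs the silyl triflate, and the non-nucleophilic base leaves the primary iodide untouched.

Step 7
Reactants: 12 4-hydroxy-2-methoxybenzaldehyde
Product: 13 4-(tert-butyldimethylsilyloxy)-2-methoxybenzaldehyde
Conditions: TBSCl, imidazole, CH2Cl2, rt
Reagents that add atoms: tert-butyldimethylsilyl chloride, CC(C)(C)[Si](C)(C)Cl
Why: Imidazole-promoted O-silylation of a phenol is routine and masks the ring B hydroxyl with a group that is lost in the final fluoride step.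

Step 8
Reactants: 13 4-(tert-butyldimethylsilyloxy)-2-methoxybenzaldehyde
Product: 14 [4-(tert-butyldimethylsilyloxy)-2-methoxyphenyl]methanol
Conditions: NaBH4, MeOH, 0 °C
Reagents that add atoms: none
Why: Borohydride reduction of the aldehyde is fast at 0 °C and leaves the aryl silyl ether intact.

Step 9
Reactants: 15 1-(2,4,6-trihydroxyphenyl)ethan-1-one (2',4',6'-trihydroxyacetophenone)
Product: 16 1-(2,4,6-trihydroxy-3-iodophenyl)ethan-1-one
Conditions: NIS (1.0 equiv), MeCN, 0 °C, dark
Reagents that add atoms: N-iodosuccinimide, O=C1CCC(=O)N1I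
Why: Electrophilic aromatic iodination of the activated ring gives one mono-iodide because the two free ring positions of 15 are equivalent, and the iodine marks the future C8.

Step 10
Reactants: 16 1-(2,4,6-trihydroxy-3-iodophenyl)ethan-1-one
Product: 17 1-[2-hydroxy-3-iodo-4,6-bis(triisopropylsilyloxy)phenyl]ethan-1-one
Conditions: TIPSCl (2.2 equiv), imidazole, DMF, 0 °C → rt
Reagents that add atoms: triisopropylsilyl chloride, CC(C)[Si](Cl)(C(C)C)C(C)C
Why: Regioselective O-silylation, in which the unchelated O4–H reacts first and the O6–H with one open flank second, while the O2–H wedged between iodine and the acetyl group keeps the hydrogen bond to C=O and is too hindered for the bulky silyl chloride, which leaves the future O8a free.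

Step 11
Reactants: 17 1-[2-hydroxy-3-iodo-4,6-bis(triisopropylsilyloxy)phenyl]ethan-1-one; 14 [4-(tert-butyldimethylsilyloxy)-2-methoxyphenyl]methanol
Product: 18 1-{2-[(4-TBSO-2-methoxybenzyl)oxy]-3-iodo-4,6-bis(triisopropylsilyloxy)phenyl}ethan-1-one
Conditions: PPh3, DIAD, THF, 0 °C → rt
Reagents that add atoms: none
Why: Mitsunobu etherification of the acidic chelated phenol with a primary benzylic alcohol works under neutral conditions and avoids both the unstable electron-rich benzyl halide and carbonate bases that would strip aryl silyl ethers.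

Step 12
Reactants: 11 triethyl{[(5S)-6-iodo-2-methyl-5-(prop-1-en-2-yl)hexan-2-yl]oxy}silane; 18 1-{2-[(4-TBSO-2-methoxybenzyl)oxy]-3-iodo-4,6-bis(triisopropylsilyloxy)phenyl}ethan-1-one
Product: 20 1-{2-[(4-TBSO-2-methoxybenzyl)oxy]-3-[(2R)-5-methyl-2-(prop-1-en-2-yl)-5-(triethylsilyloxy)hexyl]-4,6-bis(triisopropylsilyloxy)phenyl}ethan-1-one, via alkylzinc iodide 19 (not isolated)
Conditions: 11, Zn dust, LiCl, THF, 40 °C; then 18, Pd(OAc)2 (3 mol%), SPhos (6 mol%), THF, rt → 45 °C
Reagents that add atoms: none
Why: Negishi sp3–sp2 coupling, in which the alkylzinc from LiCl-assisted zinc insertion tolerates the ketone and the silyl ethers, and the bulky biarylphosphine on zerovalent palladium promotes oxidative addition at the di-ortho-oxygenated C–I bond and reductive elimination ahead of β-hydride elimination, so the stereocentre β to the metal is carried over unchanged.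

Step 13
Reactants: 20 1-{2-[(4-TBSO-2-methoxybenzyl)oxy]-3-[(2R)-5-methyl-2-(prop-1-en-2-yl)-5-(triethylsilyloxy)hexyl]-4,6-bis(triisopropylsilyloxy)phenyl}ethan-1-one
Product: 23 2-diazo-1-{2-[(4-TBSO-2-methoxybenzyl)oxy]-3-[(2R)-5-methyl-2-(prop-1-en-2-yl)-5-(triethylsilyloxy)hexyl]-4,6-bis(triisopropylsilyloxy)phenyl}ethan-1-one, via lithium enolate 21 (not isolated), via trifluoroacetyl diketone 22 (not isolated)
Conditions: LiN(SiMe3)2, THF, −78 °C; CF3CO2CH2CF3, −78 °C; aq. NH4Cl; then MsN3, Et3N, H2O (1 equiv), MeCN, rt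
Reagents that add atoms: methanesulfonyl azide, CS(=O)(=O)N=[N+]=[N-]
Why: Detrifluoroacetylative (Regitz-type) diazo transfer, in which Claisen condensation of the kinetic methyl ketone enolate with the trifluoroacetate activates the α-carbon and the sulfonyl azide then delivers N2 with loss of the trifluoroacetyl group, all under conditions that the silyl ethers and the benzylic ether tolerate.

Step 14
Reactants: 23 2-diazo-1-{2-[(4-TBSO-2-methoxybenzyl)oxy]-3-[(2R)-5-methyl-2-(prop-1-en-2-yl)-5-(triethylsilyloxy)hexyl]-4,6-bis(triisopropylsilyloxy)phenyl}ethan-1-one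
Product: 24 (2S)-2-(4-TBSO-2-methoxyphenyl)-8-[(2R)-5-methyl-2-(prop-1-en-2-yl)-5-(triethylsilyloxy)hexyl]-5,7-bis(triisopropylsilyloxy)chroman-4-one
Conditions: Rh2(PTTL)4 (2 mol%, enantiomer giving 24), CH2Cl2, 4 Å MS, slow addition of 23, −20 → 0 °C
Reagents that add atoms: none
Why: The divalent rhodium carboxylate expels N2 from 23 to give an electrophilic carbenoid at C3, which inserts into one of the two diastereotopic C2–H bonds of the O1–CH2–aryl unit through a concerted, asynchronous three-centre transition state with hydride-transfer character and so forms C2–C3. The closest known reaction type is the chiral dirhodium carboxylate-catalysed intramolecular C–H insertion of ortho-alkoxyaryl diazoketones to chroman-4-ones. Ring C closes as a six-membered ring by 1,6-insertion (C3 reaches C2 across C4, C4a, C8a and O1), since this is the only position in reach where a C–H bond is activated by both an ether oxygen and an electron-rich arene. The new C2 centre is set by the chiral ligand sphere of the catalyst (catalyst control, the C2'' centre being too remote to interfere) and is expected as 2S. The step needs chemoselectivity for C–H insertion over attack on the O1 lone pair (oxonium ylide and [1,2]-benzyl shift), on O5, on ring B or on the isopropenyl group. This is secured by the hydridic C2–H (donor-substituted ring B plus O1), the low basicity of the aryl ether oxygen, the bulky TIPS group on O5, the bulky catalyst and slow addition at low temperature.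

Step 15
Reactants: 24 (2S)-2-(4-TBSO-2-methoxyphenyl)-8-[(2R)-5-methyl-2-(prop-1-en-2-yl)-5-(triethylsilyloxy)hexyl]-5,7-bis(triisopropylsilyloxy)chroman-4-one
Product: 25 (2S)-5,7-dihydroxy-2-(4-hydroxy-2-methoxyphenyl)-8-[(2R)-5-hydroxy-5-methyl-2-(prop-1-en-2-yl)hexyl]chroman-4-one (CNP0137998.2)
Conditions: HF·pyridine, pyridine, THF, 0 °C → rt
Reagents that add atoms: none
Why: Global fluoride desilylation removes the three aryl silyl ethers and the tertiary TES ether in one operation, and the buffered, non-basic medium avoids phenoxide-triggered retro-oxa-Michael opening of ring C, so C2 keeps its configuration.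

**Compound list**

1 | (S)-4-benzyloxazolidin-2-one | O=C1N[C@@H](Cc2ccccc2)CO1 | starting material
2 | 3-methylbut-2-enoyl chloride | CC(C)=CC(=O)Cl | starting material
3 | lithium (S)-4-benzyl-2-oxooxazolidin-3-ide (formed in situ) | [Li+].O=C1[N-][C@@H](Cc2ccccc2)CO1 | intermediate
4 | (S)-4-benzyl-3-(3-methylbut-2-enoyl)oxazolidin-2-one | CC(C)=CC(=O)N1[C@@H](Cc2ccccc2)COC1=O | intermediate
5 | prenyl bromide (1-bromo-3-methylbut-2-ene) | CC(C)=CCBr | starting material
6 | sodium (Z)-dienolate of 4 (formed in situ) | [Na+].C=C(C)/C=C(\[O-])N1[C@@H](Cc2ccccc2)COC1=O | intermediate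
7 | (S)-4-benzyl-3-[(2S)-5-methyl-2-(prop-1-en-2-yl)hex-4-enoyl]oxazolidin-2-one | C=C(C)[C@H](CC=C(C)C)C(=O)N1[C@@H](Cc2ccccc2)COC1=O | intermediate
8 | (S)-4-benzyl-3-[(2S)-3-(3,3-dimethyloxiran-2-yl)-2-(prop-1-en-2-yl)propanoyl]oxazolidin-2-one, both epimers at the oxirane CH | C=C(C)[C@H](CC2OC2(C)C)C(=O)N1[C@@H](Cc3ccccc3)COC1=O | intermediate
9 | (2S)-5-methyl-2-(prop-1-en-2-yl)hexane-1,5-diol | C=C(C)[C@H](CCC(C)(C)O)CO | intermediate
10 | (5S)-6-iodo-2-methyl-5-(prop-1-en-2-yl)hexan-2-ol | C=C(C)[C@H](CCC(C)(C)O)CI | intermediate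
11 | triethyl{[(5S)-6-iodo-2-methyl-5-(prop-1-en-2-yl)hexan-2-yl]oxy}silane | C=C(C)[C@H](CCC(C)(C)O[Si](CC)(CC)CC)CI | intermediate
12 | 4-hydroxy-2-methoxybenzaldehyde | COc1cc(O)ccc1C=O | starting material
13 | 4-(tert-butyldimethylsilyloxy)-2-methoxybenzaldehyde | COc1cc(O[Si](C)(C)C(C)(C)C)ccc1C=O | intermediate
14 | [4-(tert-butyldimethylsilyloxy)-2-methoxyphenyl]methanol | COc1cc(O[Si](C)(C)C(C)(C)C)ccc1CO | intermediate
15 | 1-(2,4,6-trihydroxyphenyl)ethan-1-one | CC(=O)c1c(O)cc(O)cc1O | starting material
16 | 1-(2,4,6-trihydroxy-3-iodophenyl)ethan-1-one | CC(=O)c1c(O)cc(O)c(I)c1O | intermediate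
17 | 1-[2-hydroxy-3-iodo-4,6-bis(triisopropylsilyloxy)phenyl]ethan-1-one | CC(=O)c1c(O[Si](C(C)C)(C(C)C)C(C)C)cc(O[Si](C(C)C)(C(C)C)C(C)C)c(I)c1O | intermediate
18 | 1-{2-[(4-TBSO-2-methoxybenzyl)oxy]-3-iodo-4,6-bis(triisopropylsilyloxy)phenyl}ethan-1-one | CC(=O)c1c(O[Si](C(C)C)(C(C)C)C(C)C)cc(O[Si](C(C)C)(C(C)C)C(C)C)c(I)c1OCc1ccc(O[Si](C)(C)C(C)(C)C)cc1OC | intermediate
19 | {(2S)-5-methyl-2-(prop-1-en-2-yl)-5-(triethylsilyloxy)hexyl}zinc iodide (formed in situ) | C=C(C)[C@H](CCC(C)(C)O[Si](CC)(CC)CC)C[Zn]I | intermediate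
20 | ring A methyl ketone: 1-{2-[(4-TBSO-2-methoxybenzyl)oxy]-3-[(2R)-5-methyl-2-(prop-1-en-2-yl)-5-(triethylsilyloxy)hexyl]-4,6-bis(triisopropylsilyloxy)phenyl}ethan-1-one | C=C(C)[C@H](CCC(C)(C)O[Si](CC)(CC)CC)Cc1c(O[Si](C(C)C)(C(C)C)C(C)C)cc(O[Si](C(C)C)(C(C)C)C(C)C)c(C(C)=O)c1OCc1ccc(O[Si](C)(C)C(C)(C)C)cc1OC | intermediate
21 | lithium enolate of 20 (formed in situ) | C=C(C)[C@H](CCC(C)(C)O[Si](CC)(CC)CC)Cc1c(O[Si](C(C)C)(C(C)C)C(C)C)cc(O[Si](C(C)C)(C(C)C)C(C)C)c(C(=C)[O-])c1OCc1ccc(O[Si](C)(C)C(C)(C)C)cc1OC.[Li+] | intermediate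
22 | 4,4,4-trifluoro-1-aryl-butane-1,3-dione from 20 (aryl as in 20; used crude) | C=C(C)[C@H](CCC(C)(C)O[Si](CC)(CC)CC)Cc1c(O[Si](C(C)C)(C(C)C)C(C)C)cc(O[Si](C(C)C)(C(C)C)C(C)C)c(C(=O)CC(=O)C(F)(F)F)c1OCc1ccc(O[Si](C)(C)C(C)(C)C)cc1OC | intermediate
23 | ring A diazoketone (key-step precursor): 2-diazo-1-aryl-ethan-1-one, aryl as in 20 | C=C(C)[C@H](CCC(C)(C)O[Si](CC)(CC)CC)Cc1c(O[Si](C(C)C)(C(C)C)C(C)C)cc(O[Si](C(C)C)(C(C)C)C(C)C)c(C(=O)C=[N+]=[N-])c1OCc1ccc(O[Si](C)(C)C(C)(C)C)cc1OC | intermediate
24 | fully silylated (2S,2''R)-flavanone: (2S)-2-(4-TBSO-2-methoxyphenyl)-8-[(2R)-5-methyl-2-(prop-1-en-2-yl)-5-(triethylsilyloxy)hexyl]-5,7-bis(triisopropylsilyloxy)chroman-4-one | C=C(C)[C@H](CCC(C)(C)O[Si](CC)(CC)CC)Cc1c(O[Si](C(C)C)(C(C)C)C(C)C)cc(O[Si](C(C)C)(C(C)C)C(C)C)c2c1O[C@H](c1ccc(O[Si](C)(C)C(C)(C)C)cc1OC)CC2=O | intermediate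
25 | (2S)-5,7-dihydroxy-2-(4-hydroxy-2-methoxyphenyl)-8-[(2R)-5-hydroxy-5-methyl-2-(prop-1-en-2-yl)hexyl]chroman-4-one | C=C(C)[C@H](CCC(C)(C)O)Cc1c(O)cc(O)c2c1O[C@H](c1ccc(O)cc1OC)CC2=O | target

**Step count**

Total steps: 15. Longest linear sequence: 10 steps (steps 1–6, then 12–15).

**Steps most likely to fail**

1. Step 14. The carbenoid may attack the lone pair of O1 faster than it inserts into C2–H, which leads through an oxonium ylide to a [1,2]-shift of the benzyl group. Discrimination between the two diastereotopic C2–H bonds may also be poor.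
   Fallback: ring C is closed by oxa-Michael addition instead, and C2 is resolved by separation. The fallback sets out from phenol 17 and aldehyde 13 and comes back to the route at 24. Amine-catalysed Claisen–Schmidt condensation of 17 with 13 (pyrrolidine, EtOH, 60 °C; no hydroxide, so the aryl silyl ethers persist) should give the 2'-hydroxychalcone F1. With NaOAc in refluxing EtOH the free phenol of F1 adds to the enone (6-endo oxa-Michael) to give the racemic 8-iodoflavanone F2. Negishi coupling of F2 with the organozinc 19 (Pd(OAc)2, SPhos, THF) then installs the side chain and gives 24 together with its C2 epimer F3. Because C2'' is fixed, these two are diastereomers and are to be separated by preparative HPLC; F3 can be fed back by base-mediated ring opening and reclosure (NaOAc, EtOH).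

2. Step 12. Oxidative addition and transmetalation at the C–I bond flanked by two oxygen substituents may be slow, so that protonation of the organozinc or β-hydride elimination from the alkylpalladium intermediate takes over and the side chain is lost.
   Fallback: the organometallic partner is changed to a boron ate complex, i.e. a B-alkyl Suzuki–Miyaura coupling. The fallback sets out from iodide 11 and aryl iodide 18 and comes back at 20. Lithium–iodine exchange on 11 (t-BuLi, 2 equiv, Et2O, −78 °C) gives the alkyllithium F4, which is trapped with B-methoxy-9-borabicyclo[3.3.1]nonane to give the lithium borinate F5. This ate complex is coupled with 18 (PdCl2(dppf), AsPh3, aq. K3PO4, DMF, rt) to give 20. Boron-to-palladium transfer from the ate complex is fast at room temperature and involves no reagent that can be protonated, and the bidentate ligand disfavours β-hydride elimination.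

3. Step 10. The two hydrogen-bonded ortho phenols may not be differentiated well enough, so that silylation takes place at O2 instead of O6 and the benzyl group would later end up on the wrong oxygen.
   Fallback: the order of silylation and iodination is inverted, so that the regiochemical decision moves from the oxygen atoms to the ring. The fallback sets out from 15 and comes back at 17. Disilylation of 15 (TIPSCl, 2.2 equiv, imidazole, DMF) gives 1-[2-hydroxy-4,6-bis(triisopropylsilyloxy)phenyl]ethan-1-one F6 without any regiochemical choice, because the two ortho hydroxyls of 15 are equivalent. Electrophilic iodination of F6 (NIS, MeCN, 0 °C) is then expected ortho to the remaining free phenol, at the carbon between OH and one OTIPS group and not at the carbon shielded between two OTIPS groups, which gives 17.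

**Further compounds**

F1 | step 14 | (E)-1-[2-hydroxy-3-iodo-4,6-bis(triisopropylsilyloxy)phenyl]-3-[4-(tert-butyldimethylsilyloxy)-2-methoxyphenyl]prop-2-en-1-one | O=C(/C=C/c1ccc(O[Si](C)(C)C(C)(C)C)cc1OC)c1c(O[Si](C(C)C)(C(C)C)C(C)C)cc(O[Si](C(C)C)(C(C)C)C(C)C)c(I)c1O
F2 | step 14 | racemic 2-[4-(tert-butyldimethylsilyloxy)-2-methoxyphenyl]-8-iodo-5,7-bis(triisopropylsilyloxy)chroman-4-one | O=C1CC(c2ccc(O[Si](C)(C)C(C)(C)C)cc2OC)Oc2c(I)c(O[Si](C(C)C)(C(C)C)C(C)C)cc(O[Si](C(C)C)(C(C)C)C(C)C)c12
F3 | step 14 | (2R,2''R)-epimer of 24 | C=C(C)[C@H](CCC(C)(C)O[Si](CC)(CC)CC)Cc1c(O[Si](C(C)C)(C(C)C)C(C)C)cc(O[Si](C(C)C)(C(C)C)C(C)C)c2c1O[C@@H](c1ccc(O[Si](C)(C)C(C)(C)C)cc1OC)CC2=O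
F4 | step 12 | {(2S)-5-methyl-2-(prop-1-en-2-yl)-5-(triethylsilyloxy)hexyl}lithium | C=C(C)[C@H](CCC(C)(C)O[Si](CC)(CC)CC)C[Li]
F5 | step 12 | lithium 9-methoxy-9-{(2S)-5-methyl-2-(prop-1-en-2-yl)-5-(triethylsilyloxy)hexyl}-9-borabicyclo[3.3.1]nonan-9-uide | [Li+].C=C(C)[C@H](CCC(C)(C)O[Si](CC)(CC)CC)C[B-]1(OC)C2CCCC1CCC2
F6 | step 10 | 1-[2-hydroxy-4,6-bis(triisopropylsilyloxy)phenyl]ethan-1-one | CC(=O)c1c(O)cc(O[Si](C(C)C)(C(C)C)C(C)C)cc1O[Si](C(C)C)(C(C)C)C(C)C
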